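**Plan**
1. Ring A is the 3,5-dibromo-2-methoxyphenoxy ring. Ring B is the phenol ring, numbered C1 (OH), C2 (O–ring A), C3 (Br), C4 (H), C5 (Br), C6 (Br). The feature used is that the ether oxygen on C2 and the bromine on C3 sit on adjacent carbons, and the oxygen on C1 beside them can be carried as a pinacolboryl group.
2. Retrosynthesis: the C6–Br bond is cut first (late ortho bromination), then C1–O is traced back to C1–B. The O–C2 and C3–Br bonds are then cut together, giving a C2≡C3 aryne of ring B flanked by boron, the phenoxide of ring A and an electrophilic bromine source.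
3. Forward: the iodo triflate that releases the aryne is made from 4-bromophenol in three steps, and the ring A phenol from 3,5-dibromosalicylaldehyde in two. They are joined in step 6, after which boron is oxidised and C6 is brominated. No ring is formed in any step; both benzene rings are bought.
4. Stereochemistry: the target has no stereocentre, so only regiochemistry has to be controlled (boryl-directed addition to the aryne, hydroxyl-directed final bromination).

Key step: step 6

Remark: the phenol of 4-bromo-2,6-diiodophenol is carried unprotected through the iodine–magnesium exchange as its chloromagnesium salt, which removes a protection and a deprotection step.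

**Route**

Step 1
Reactants: 1 4-bromophenol
Product: 2 4-bromo-2,6-diiodophenol
Conditions: I2 (1.5 equiv), 30% aq. H2O2 (3 equiv), H2O, 50 °C
Reagents that add atoms: iodine, II
Why: Oxidative electrophilic aromatic iodination, in which the hydroxyl activates both ortho carbons, the para carbon is blocked by bromine and H2O2 returns the iodide formed to I2.

Step 2
Reactants: 2 4-bromo-2,6-diiodophenol; 3 2-isopropoxy-4,4,5,5-tetramethyl-1,3,2-dioxaborolane
Product: 6 4-bromo-2-iodo-6-(4,4,5,5-tetramethyl-1,3,2-dioxaborolan-2-yl)phenol, via chloromagnesium phenoxide 4 (not isolated), via ring-magnesiated phenoxide 5 (not isolated)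
Conditions: MeMgCl (1.0 equiv), THF, −30 °C; iPrMgCl·LiCl (1.1 equiv), −30 → 0 °C; 3 (1.3 equiv), −30 °C → rt; 1 M HCl work-up
Reagents that add atoms: none
Why: Halogen–magnesium exchange on an unprotected phenol followed by electrophilic borylation; once MeMgCl has formed phenoxide 4, exchange with iPrMgCl·LiCl should stop after one of the two equivalent ortho iodines, because the electron-rich doubly metalated 5 no longer exchanges and the para bromine is far slower than iodine, and the aryl Grignard is then trapped by borate 3.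

Step 3
Reactants: 6 4-bromo-2-iodo-6-(4,4,5,5-tetramethyl-1,3,2-dioxaborolan-2-yl)phenol
Product: 7 4-bromo-2-iodo-6-(4,4,5,5-tetramethyl-1,3,2-dioxaborolan-2-yl)phenyl trifluoromethanesulfonate
Conditions: Tf2O (1.2 equiv), pyridine (2 equiv), CH2Cl2, 0 °C → rt
Reagents that add atoms: trifluoromethanesulfonic anhydride (Tf2O), O=S(=O)(OS(=O)(=O)C(F)(F)F)C(F)(F)F
Why: O-Sulfonylation (triflation) of the phenol, which leaves the neighbouring pinacol boronate and the aryl halides untouched.

Step 4
Reactants: 8 3,5-dibromosalicylaldehyde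
Product: 9 3,5-dibromo-2-methoxybenzaldehyde
Conditions: MeI (1.5 equiv), K2CO3 (2 equiv), DMF, rt
Reagents that add atoms: iodomethane (MeI), CI
Why: Williamson ether synthesis, in which K2CO3 deprotonates the acidic, bromine-flanked phenol and the phenoxide is methylated while the aldehyde stays inert.

Step 5
Reactants: 9 3,5-dibromo-2-methoxybenzaldehyde
Product: 11 3,5-dibromo-2-methoxyphenol, via aryl formate 10 (not isolated)
Conditions: mCPBA (1.5 equiv), CH2Cl2, 40 °C; then MeOH, cat. HCl, rt
Reagents that add atoms: 3-chloroperbenzoic acid (mCPBA), OOC(=O)c1cccc(Cl)c1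
Why: Baeyer–Villiger oxidation in which the aryl group, assisted by its ortho methoxy substituent, migrates in preference to hydride to give formate 10, which acid-catalysed methanolysis cleaves to the phenol.

Step 6
Reactants: 7 4-bromo-2-iodo-6-(4,4,5,5-tetramethyl-1,3,2-dioxaborolan-2-yl)phenyl trifluoromethanesulfonate; 11 3,5-dibromo-2-methoxyphenol
Product: 16 2-[3,5-dibromo-2-(3,5-dibromo-2-methoxyphenoxy)phenyl]-4,4,5,5-tetramethyl-1,3,2-dioxaborolane, via chloromagnesium phenoxide 12 (not isolated), via magnesiated triflate 13 (not isolated), via borylaryne 14 (not isolated), via arylmagnesium adduct 15 (not isolated)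
Conditions: 11 (1.5 equiv), iPrMgCl·LiCl (1.5 equiv), THF, 0 °C; 7 (1.0 equiv), −78 °C; iPrMgCl·LiCl (1.05 equiv, slow addition), −78 → 0 °C; BrCl2C–CCl2Br (2.0 equiv), −40 °C → rt
Reagents that add atoms: 1,2-dibromo-1,1,2,2-tetrachloroethane, BrC(Cl)(Cl)C(Cl)(Cl)Br
Why: Proposed new method: iPrMgCl·LiCl first turns 11 into phenoxide 12 and then exchanges the C3 iodine of 7 to give 13, which loses ClMgOTf to form the C2≡C3 aryne 14; 12 adds through oxygen at C2, and the arylmagnesium 15 left at C3 is brominated by BrCl2C–CCl2Br with loss of Cl2C=CCl2. The closest known reactions are the ortho-selective addition of amines to 3-borylbenzynes generated by iodine–magnesium exchange of iodoaryl triflates, and the aryne 1,2-difunctionalisation in which a magnesium thiolate or amide adds and the resulting arylmagnesium is trapped by an electrophile; an electron-poor phenoxide as the nucleophile is the untested element. No ring is closed and no stereocentre is formed. The selectivity needed is O–C2 over O–C3: the electropositive boryl group at C1 and the inductively withdrawing bromine at C5 both favour carbanion character at C3, and the Lewis acidic boron can bind the phenoxide as a borate and hand it to the neighbouring C2. Chemoselectivity should follow from rates: exchange at iodine outpaces exchange at any aryl bromine and consumes the slowly added iPrMgCl·LiCl before it can add to the aryne, and 15 is kept cold until the bromine source is added.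

Step 7
Reactants: 16 2-[3,5-dibromo-2-(3,5-dibromo-2-methoxyphenoxy)phenyl]-4,4,5,5-tetramethyl-1,3,2-dioxaborolane
Product: 17 3,5-dibromo-2-(3,5-dibromo-2-methoxyphenoxy)phenol
Conditions: NaBO3·4H2O (3 equiv), THF/H2O (1:1), rt
Reagents that add atoms: sodium perborate (NaBO3·4H2O), [Na+].[O-]OB=O
Why: Oxidation of an arylboronate, in which hydroperoxide adds to boron and the aryl group shifts from boron to oxygen at the same carbon, under conditions mild enough for the aryl bromides and the diaryl ether.

Step 8
Reactants: 17 3,5-dibromo-2-(3,5-dibromo-2-methoxyphenoxy)phenol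
Product: 18 2,3,5-tribromo-6-(3,5-dibromo-2-methoxyphenoxy)phenol (CNP0282108.0)
Conditions: NBS (1.0 equiv), iPr2NH (0.1 equiv), CH2Cl2, 0 °C → rt
Reagents that add atoms: N-bromosuccinimide (NBS), O=C1CCC(=O)N1Br
Why: Amine-mediated ortho-selective electrophilic bromination, in which the N-bromoamine formed from NBS and iPr2NH hydrogen-bonds to the phenol and delivers bromine to the free ortho carbon C6, while the para carbon C4 is buttressed between the bromines at C3 and C5 and ring A is a deactivated aryl ether.

**Compound list**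
1 | 4-bromophenol | Oc1ccc(Br)cc1 | starting material
2 | 4-bromo-2,6-diiodophenol | Oc1c(I)cc(Br)cc1I | intermediate
3 | 2-isopropoxy-4,4,5,5-tetramethyl-1,3,2-dioxaborolane | CC(C)OB1OC(C)(C)C(C)(C)O1 | starting material
4 | chloromagnesium 4-bromo-2,6-diiodophenoxide | Cl[Mg]Oc1c(I)cc(Br)cc1I | intermediate
5 | chloromagnesium 4-bromo-2-(chloromagnesio)-6-iodophenoxide | Cl[Mg]Oc1c(I)cc(Br)cc1[Mg]Cl | intermediate
6 | 4-bromo-2-iodo-6-(4,4,5,5-tetramethyl-1,3,2-dioxaborolan-2-yl)phenol | CC1(C)OB(OC1(C)C)c1cc(Br)cc(I)c1O | intermediate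
7 | 4-bromo-2-iodo-6-(4,4,5,5-tetramethyl-1,3,2-dioxaborolan-2-yl)phenyl trifluoromethanesulfonate | CC1(C)OB(OC1(C)C)c1cc(Br)cc(I)c1OS(=O)(=O)C(F)(F)F | intermediate
8 | 3,5-dibromosalicylaldehyde | O=Cc1cc(Br)cc(Br)c1O | starting material
9 | 3,5-dibromo-2-methoxybenzaldehyde | COc1c(Br)cc(Br)cc1C=O | intermediate
10 | 3,5-dibromo-2-methoxyphenyl formate | COc1c(Br)cc(Br)cc1OC=O | intermediate
11 | 3,5-dibromo-2-methoxyphenol | COc1c(O)cc(Br)cc1Br | intermediate
12 | chloromagnesium 3,5-dibromo-2-methoxyphenoxide | COc1c(O[Mg]Cl)cc(Br)cc1Br | intermediate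
13 | [5-bromo-3-(4,4,5,5-tetramethyl-1,3,2-dioxaborolan-2-yl)-2-(trifluoromethanesulfonyloxy)phenyl]magnesium chloride | CC1(C)OB(OC1(C)C)c1cc(Br)cc([Mg]Cl)c1OS(=O)(=O)C(F)(F)F | intermediate
14 | 5-bromo-3-(4,4,5,5-tetramethyl-1,3,2-dioxaborolan-2-yl)benzyne (triple bond between C2 and C3 of ring B) | CC1(C)OB(OC1(C)C)C1=CC(Br)=CC#C1 | intermediate
15 | [5-bromo-2-(3,5-dibromo-2-methoxyphenoxy)-3-(4,4,5,5-tetramethyl-1,3,2-dioxaborolan-2-yl)phenyl]magnesium chloride | COc1c(Br)cc(Br)cc1Oc1c([Mg]Cl)cc(Br)cc1B1OC(C)(C)C(C)(C)O1 | intermediate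
16 | 2-[3,5-dibromo-2-(3,5-dibromo-2-methoxyphenoxy)phenyl]-4,4,5,5-tetramethyl-1,3,2-dioxaborolane | COc1c(Br)cc(Br)cc1Oc1c(Br)cc(Br)cc1B1OC(C)(C)C(C)(C)O1 | intermediate
17 | 3,5-dibromo-2-(3,5-dibromo-2-methoxyphenoxy)phenol | COc1c(Br)cc(Br)cc1Oc1c(Br)cc(Br)cc1O | intermediate
18 | 2,3,5-tribromo-6-(3,5-dibromo-2-methoxyphenoxy)phenol | COc1c(Br)cc(Br)cc1Oc1c(Br)cc(Br)c(Br)c1O | target

**Step count**
Total: 8 steps. Longest linear sequence: 6 steps (steps 1, 2, 3, 6, 7, 8 from 4-bromophenol).

**Steps most likely to fail**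

Step 6. Capture of the short-lived aryne by the weakly nucleophilic, electron-poor aryloxide may be slower than addition of iPrMgCl·LiCl or aryne oligomerisation, or the arylmagnesium may be protonated before it is brominated. The fallback uses known chemistry, sets out from 11 and returns at 17. Nucleophilic aromatic substitution of commercial 3,5-dibromo-2-fluorobenzaldehyde (O=Cc1cc(Br)cc(Br)c1F) by 11 with K2CO3 in DMF at 90 °C should give 3,5-dibromo-2-(3,5-dibromo-2-methoxyphenoxy)benzaldehyde F1. Baeyer–Villiger oxidation with mCPBA in CH2Cl2 should then give 3,5-dibromo-2-(3,5-dibromo-2-methoxyphenoxy)phenyl formate F2, and acid-catalysed methanolysis releases phenol 17, from which step 8 follows unchanged.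

Step 8. Bromination may occur at C4, para to the hydroxyl, or twice. The fallback sets out from 17 and returns at 18. Acylation with ClC(=O)NEt2 and NaH in THF should give 3,5-dibromo-2-(3,5-dibromo-2-methoxyphenoxy)phenyl N,N-diethylcarbamate F3. Directed ortho magnesiation with TMPMgCl·LiCl (TMP = 2,2,6,6-tetramethylpiperidide) in THF at −20 °C, where the carbamate oxygen guides the base to C6, should give [4,6-dibromo-3-(3,5-dibromo-2-methoxyphenoxy)-2-(diethylcarbamoyloxy)phenyl]magnesium chloride F4. BrCl2C–CCl2Br converts this into 2,3,5-tribromo-6-(3,5-dibromo-2-methoxyphenoxy)phenyl N,N-diethylcarbamate F5, and KOH in aqueous ethanol at reflux cleaves the carbamate to 18.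

Step 2. Exchange on the phenoxide may be incomplete or go twice, or the doubly metalated species may be protonated before it is borylated. The fallback sets out from 2 and returns at 6. Protection with MOMCl and iPr2NEt in CH2Cl2 should give 5-bromo-1,3-diiodo-2-(methoxymethoxy)benzene F6. Single iodine–magnesium exchange with iPrMgCl·LiCl in THF at −40 °C, assisted by the acetal oxygen, gives [5-bromo-3-iodo-2-(methoxymethoxy)phenyl]magnesium chloride F7, which borate 3 converts into 2-[5-bromo-3-iodo-2-(methoxymethoxy)phenyl]-4,4,5,5-tetramethyl-1,3,2-dioxaborolane F8. HCl in MeOH removes the acetal to give 6.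

**Further compounds**
F1 | step 6 | 3,5-dibromo-2-(3,5-dibromo-2-methoxyphenoxy)benzaldehyde | COc1c(Br)cc(Br)cc1Oc1c(Br)cc(Br)cc1C=O
F2 | step 6 | 3,5-dibromo-2-(3,5-dibromo-2-methoxyphenoxy)phenyl formate | COc1c(Br)cc(Br)cc1Oc1c(Br)cc(Br)cc1OC=O
F3 | step 8 | 3,5-dibromo-2-(3,5-dibromo-2-methoxyphenoxy)phenyl N,N-diethylcarbamate | CCN(CC)C(=O)Oc1cc(Br)cc(Br)c1Oc1cc(Br)cc(Br)c1OC
F4 | step 8 | [4,6-dibromo-3-(3,5-dibromo-2-methoxyphenoxy)-2-(diethylcarbamoyloxy)phenyl]magnesium chloride | CCN(CC)C(=O)Oc1c([Mg]Cl)c(Br)cc(Br)c1Oc1cc(Br)cc(Br)c1OC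
F5 | step 8 | 2,3,5-tribromo-6-(3,5-dibromo-2-methoxyphenoxy)phenyl N,N-diethylcarbamate | CCN(CC)C(=O)Oc1c(Br)c(Br)cc(Br)c1Oc1cc(Br)cc(Br)c1OC
F6 | step 2 | 5-bromo-1,3-diiodo-2-(methoxymethoxy)benzene | COCOc1c(I)cc(Br)cc1I
F7 | step 2 | [5-bromo-3-iodo-2-(methoxymethoxy)phenyl]magnesium chloride | COCOc1c(I)cc(Br)cc1[Mg]Cl
F8 | step 2 | 2-[5-bromo-3-iodo-2-(methoxymethoxy)phenyl]-4,4,5,5-tetramethyl-1,3,2-dioxaborolane | COCOc1c(I)cc(Br)cc1B1OC(C)(C)C(C)(C)O1
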